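**Retrosynthetic overview**

1. Target 22 comes from chroman 20 by C3–C4 dehydrogenation. The strategy rests on the benzene ring C4a–C5–C6–C7–C8–C8a, which carries five oxygens in a row: O1 on C8a, OMe on C8, C7 and C6, and a free OH on C5 para to the C8 OMe.
2. That benzene ring is built last from the four-membered ring of cyclobutenone 17, with C4a–C5 as the new bond. The C=O carbon becomes C5–OH, the two squarate OMe carbons become C6 and C7, the C4(OMe) carbon becomes C8, and the enol-ether carbons of the dihydropyran become C8a and C4a.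
3. 17 comes from the C6-lithiated dihydropyran 15 and dimethyl squarate 14, then O-methylation. Dihydropyran 13 comes from lactol 11, made by hydroformylation of homoallylic alcohol 9, which comes from asymmetric allylation of methyl ketone 7 (sets C2).
4. 7 comes from aldehyde 4 by Wolff–Kishner reduction and Wacker oxidation. 4 comes from a formyl-endo, catalyst-controlled Diels–Alder reaction of 2-methylidenehex-5-enal 2 with (E)-3-methylpenta-1,3-diene 3 (sets C1′ and C2′).
5. Ring order: cyclohexene (step 2), dihydropyran (steps 6–7), benzene from the cyclobutenone (step 9).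

Key step: step 9

**Remarks**

- With open-chain dienes, 2-alkylacroleins are taken to add formyl-endo (the exo preference belongs to cyclopentadiene), so the formyl group ends up cis to the diene methyl. The side chain is therefore carried as the α-substituent of the dienophile, and the formyl group is reduced to the C1′ methyl.
- The sense of induction in step 2 is assigned from the accepted transition-state model, and the diol in step 5 is used as the enantiomer that delivers the drawn configuration; both antipodes of each catalyst are available.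
- Changes of R/S descriptor along the route (4, 6, 7, 9, 13, 20) come from CIP priorities only; the spatial arrangement is the same throughout.

**Route**

Step 1
Reactants: 1 hex-5-enal
Product: 2 2-methylidenehex-5-enal
Conditions: 37% aq. CH2O (1.1 equiv), pyrrolidine (10 mol%), EtCO2H (10 mol%), i-PrOH, 45 °C
Reagents that add atoms: formaldehyde, C=O
Why: Amine/acid-catalysed Mannich condensation with formaldehyde followed by β-elimination of the amine (organocatalytic α-methylenation of an aldehyde) should give the 2-alkylacrolein without touching the remote vinyl group.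

Step 2
Reactants: 2 2-methylidenehex-5-enal, 3 (E)-3-methylpenta-1,3-diene
Product: 4 (1S,2R)-1-(but-3-en-1-yl)-2,3-dimethylcyclohex-3-ene-1-carbaldehyde
Conditions: 3 (3 equiv), (S)-B-o-tolyl-diphenylprolinol oxazaborolidine·Tf2NH (20 mol%), CH2Cl2, −78 → −40 °C
Reagents that add atoms: none
Why: In this catalytic asymmetric Diels–Alder reaction the boron-bound s-trans enal should bond through Cβ to the unsubstituted diene terminus (the 1-methyl group controls regiochemistry, as with 1-vinylcyclohexene), add formyl-endo so that CHO lies cis to the C2 methyl, and be attacked on the Cα Si face (CHO > butenyl > CH2) left open by the catalyst aryl group, which sets C1 as S and C2 as R.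

Step 3
Reactants: 4 (1S,2R)-1-(but-3-en-1-yl)-2,3-dimethylcyclohex-3-ene-1-carbaldehyde
Product: 6 (1R,2S)-1-(but-3-en-1-yl)-1,2,3-trimethylcyclohex-3-ene, via hydrazone 5 (not isolated)
Conditions: N2H4·H2O, diethylene glycol, 120 °C; then KOH, 195 °C (Huang-Minlon), Ar
Reagents that add atoms: none
Why: Wolff–Kishner reduction of the non-enolisable neopentyl aldehyde should turn the formyl group into the C1 methyl cis to the C2 methyl, and the quaternary centre cannot epimerise.

Step 4
Reactants: 6 (1R,2S)-1-(but-3-en-1-yl)-1,2,3-trimethylcyclohex-3-ene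
Product: 7 4-[(1S,2S)-1,2,3-trimethylcyclohex-3-en-1-yl]butan-2-one
Conditions: PdCl2 (10 mol%), CuCl (1 equiv), O2 (1 atm), DMF/H2O 7:1, rt
Reagents that add atoms: water, O
Why: Tsuji–Wacker oxidation by Markovnikov hydroxypalladation of the monosubstituted alkene should give the methyl ketone while the hindered trisubstituted ring alkene stays uncoordinated.

Step 5
Reactants: 7 4-[(1S,2S)-1,2,3-trimethylcyclohex-3-en-1-yl]butan-2-one
Product: 9 (3R)-3-methyl-1-[(1S,2S)-1,2,3-trimethylcyclohex-3-en-1-yl]hex-5-en-3-ol, via borate ester 8 (not isolated)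
Conditions: allyl-B(OiPr)2 (1.5 equiv), 3,3′-Br2-BINOL (15 mol%; the antipode that gives (3R)-9), PhCF3/PhMe 3:1, −35 °C; aq. work-up
Reagents that add atoms: allyldiisopropoxyborane, C=CCB(OC(C)C)OC(C)C
Why: Diol-catalysed asymmetric allylboration of a ketone through a closed chair transition state (chain equatorial, methyl axial) should deliver allyl to the Si face (O > CH2 > CH3) under reagent control and set the carbinol carbon as R, the ring stereocentres being too remote to interfere.

Step 6
Reactants: 9 (3R)-3-methyl-1-[(1S,2S)-1,2,3-trimethylcyclohex-3-en-1-yl]hex-5-en-3-ol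
Product: 11 (6S)-6-methyl-6-{2-[(1S,2S)-1,2,3-trimethylcyclohex-3-en-1-yl]ethyl}oxan-2-ol (anomer mixture), via hydroxy aldehyde 10 (not isolated)
Conditions: Rh(acac)(CO)2 (1 mol%), Xantphos (3 mol%), CO/H2 1:1 (10 bar), PhMe, 70 °C
Reagents that add atoms: carbon monoxide, [C-]#[O+]
Why: Linear-selective Rh-catalysed hydroformylation of the terminal alkene should give the δ-hydroxy aldehyde, which closes to the six-membered lactol, and the trisubstituted ring alkene is inert under these conditions.

Step 7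
Reactants: 11 (6S)-6-methyl-6-{2-[(1S,2S)-1,2,3-trimethylcyclohex-3-en-1-yl]ethyl}oxan-2-ol
Product: 13 (2S)-2-methyl-2-{2-[(1S,2S)-1,2,3-trimethylcyclohex-3-en-1-yl]ethyl}-3,4-dihydro-2H-pyran, via anomeric mesylate 12 (not isolated)
Conditions: MsCl (1.5 equiv), Et3N (4 equiv), CH2Cl2, 0 °C → reflux
Reagents that add atoms: none
Why: Anomeric mesylation and base-mediated loss of methanesulfonate (lactol dehydration) should give the cyclic enol ether under non-acidic conditions that spare the tertiary ether and the ring alkene.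

Step 8
Reactants: 13 (2S)-2-methyl-2-{2-[(1S,2S)-1,2,3-trimethylcyclohex-3-en-1-yl]ethyl}-3,4-dihydro-2H-pyran, 14 dimethyl squarate
Product: 17 2,3,4-trimethoxy-4-[(2S)-2-methyl-2-{2-[(1S,2S)-1,2,3-trimethylcyclohex-3-en-1-yl]ethyl}-3,4-dihydro-2H-pyran-6-yl]cyclobut-2-en-1-one (both C4 epimers), via vinyllithium 15 (not isolated), via lithium alkoxide 16 (not isolated)
Conditions: t-BuLi (1.1 equiv), THF, −78 → 0 °C; cannulate into 14 (1.2 equiv), THF, −78 °C; MeOTf (1.5 equiv), −78 → 0 °C
Reagents that add atoms: methyl trifluoromethanesulfonate, COS(=O)(=O)C(F)(F)F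
Why: α-Alkoxyvinyl lithiation of the enol ether at C6, 1,2-addition to one squarate carbonyl and in-flask O-methylation of the tertiary lithium alkoxide are standard squarate chemistry, and the new cyclobutenone C4 centre may form as both epimers because it becomes sp2 in step 9.

Step 9
Reactants: 17 2,3,4-trimethoxy-4-[(2S)-2-methyl-2-{2-[(1S,2S)-1,2,3-trimethylcyclohex-3-en-1-yl]ethyl}-3,4-dihydro-2H-pyran-6-yl]cyclobut-2-en-1-one
Product: 20 (2R)-6,7,8-trimethoxy-2-methyl-2-{2-[(1S,2S)-1,2,3-trimethylcyclohex-3-en-1-yl]ethyl}chroman-5-ol, via dienylketene 18 (not isolated), via cyclohexadienone 19 (not isolated)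
Conditions: p-xylene (0.01 M, degassed), 138 °C, Ar
Reagents that add atoms: none
Why: Heating should open the strained cyclobutenone by conrotatory 4π electrocyclic cleavage of C1–C4 to dienylketene 18, whose ketene carbon closes onto C5 of the dihydropyran enol ether in a thermally allowed disrotatory 6π electrocyclisation to cyclohexa-2,4-dienone 19, and enolisation of the C4a–H then gives the phenol. The closest known reaction is the Moore rearrangement of 4-alkenyl-4-alkoxycyclobutenones from squarate esters, including 4-(dihydropyran-6-yl) cases, to annulated hydroquinone monoethers. The one ring closed is the benzene ring, by 6π electrocyclisation forming C4a–C5. No new stereocentre survives: the sp3 C4a of 19 is lost on aromatisation, both C4 epimers of 17 converge, and C2 and the two cyclohexene centres are not involved. The step needs the right torquoselectivity, and the donor methoxy group on C4 should rotate outward, which swings the dihydropyranyl alkene inward next to the ketene; the regiochemistry (C=O carbon to C5–OH, C4 to C8–OMe, C2/C3 to C6/C7) is then fixed by connectivity. Dilute, degassed solution under argon should keep the ketene from intermolecular reactions and the hydroquinone monoether from air oxidation.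

Step 10
Reactants: 20 (2R)-6,7,8-trimethoxy-2-methyl-2-{2-[(1S,2S)-1,2,3-trimethylcyclohex-3-en-1-yl]ethyl}chroman-5-ol
Product: 22 (2R)-6,7,8-trimethoxy-2-methyl-2-{2-[(1S,2S)-1,2,3-trimethylcyclohex-3-en-1-yl]ethyl}-2H-chromen-5-ol, via ortho-quinone methide 21 (not isolated)
Conditions: DDQ (1.1 equiv), anhydrous PhH, 80 °C, Ar
Reagents that add atoms: none
Why: Quinone dehydrogenation of a chroman, in which DDQ should oxidise the electron-rich phenol to the ortho-quinone methide by removal of the C4 hydrogen and a prototropic shift from C3 then re-aromatises to the 2H-chromene, leaving the quaternary C2 untouched.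

**Compound list**

1 | hex-5-enal | C=CCCCC=O | starting material
2 | 2-methylidenehex-5-enal | C=CCCC(=C)C=O | intermediate
3 | (E)-3-methylpenta-1,3-diene | C=C/C(C)=C/C | starting material
4 | (1S,2R)-1-(but-3-en-1-yl)-2,3-dimethylcyclohex-3-ene-1-carbaldehyde | C=CCC[C@]1(C=O)CCC=C(C)[C@H]1C | intermediate
5 | hydrazone of 4 | C=CCC[C@]1(C=NN)CCC=C(C)[C@H]1C | intermediate
6 | (1R,2S)-1-(but-3-en-1-yl)-1,2,3-trimethylcyclohex-3-ene | C=CCC[C@]1(C)CCC=C(C)[C@H]1C | intermediate
7 | 4-[(1S,2S)-1,2,3-trimethylcyclohex-3-en-1-yl]butan-2-one | CC(=O)CC[C@]1(C)CCC=C(C)[C@H]1C | intermediate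
8 | diisopropyl borate ester of 9 | C=CC[C@@](C)(CC[C@]1(C)CCC=C(C)[C@H]1C)OB(OC(C)C)OC(C)C | intermediate
9 | (3R)-3-methyl-1-[(1S,2S)-1,2,3-trimethylcyclohex-3-en-1-yl]hex-5-en-3-ol | C=CC[C@@](C)(CC[C@]1(C)CCC=C(C)[C@H]1C)O | intermediate
10 | (5S)-5-hydroxy-5-methyl-7-[(1S,2S)-1,2,3-trimethylcyclohex-3-en-1-yl]heptanal | O=CCCC[C@@](C)(CC[C@]1(C)CCC=C(C)[C@H]1C)O | intermediate
11 | (6S)-6-methyl-6-{2-[(1S,2S)-1,2,3-trimethylcyclohex-3-en-1-yl]ethyl}oxan-2-ol (anomer mixture) | OC1CCC[C@@](C)(CC[C@]2(C)CCC=C(C)[C@H]2C)O1 | intermediate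
12 | anomeric methanesulfonate of 11 | CS(=O)(=O)OC1CCC[C@@](C)(CC[C@]2(C)CCC=C(C)[C@H]2C)O1 | intermediate
13 | (2S)-2-methyl-2-{2-[(1S,2S)-1,2,3-trimethylcyclohex-3-en-1-yl]ethyl}-3,4-dihydro-2H-pyran | C1=CCC[C@@](C)(CC[C@]2(C)CCC=C(C)[C@H]2C)O1 | intermediate
14 | dimethyl squarate (3,4-dimethoxycyclobut-3-ene-1,2-dione) | COC1=C(OC)C(=O)C1=O | starting material
15 | 6-lithio derivative of 13 | [Li]C1=CCC[C@@](C)(CC[C@]2(C)CCC=C(C)[C@H]2C)O1 | intermediate
16 | lithium 2,3-dimethoxy-4-oxo-1-(dihydropyran-6-yl)cyclobut-2-en-1-olate from 15 and 14 | [Li]OC1(C2=CCC[C@@](C)(CC[C@]3(C)CCC=C(C)[C@H]3C)O2)C(OC)=C(OC)C1=O | intermediate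
17 | 2,3,4-trimethoxy-4-[(2S)-2-methyl-2-{2-[(1S,2S)-1,2,3-trimethylcyclohex-3-en-1-yl]ethyl}-3,4-dihydro-2H-pyran-6-yl]cyclobut-2-en-1-one (both C4 epimers) | COC1=C(OC)C(OC)(C2=CCC[C@@](C)(CC[C@]3(C)CCC=C(C)[C@H]3C)O2)C1=O | intermediate
18 | (Z)-2,3,4-trimethoxy-4-(dihydropyran-6-yl)buta-1,3-dien-1-one (dienylketene from 17) | O=C=C(OC)/C(OC)=C(OC)\C1=CCC[C@@](C)(CC[C@]2(C)CCC=C(C)[C@H]2C)O1 | intermediate
19 | 6,7,8-trimethoxy-2-methyl-2-(side chain)-2,3,4,4a-tetrahydro-5H-chromen-5-one (cyclohexa-2,4-dienone, C4a epimers) | O=C1C(OC)=C(OC)C(OC)=C2O[C@](C)(CC[C@]3(C)CCC=C(C)[C@H]3C)CCC12 | intermediate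
20 | (2R)-6,7,8-trimethoxy-2-methyl-2-{2-[(1S,2S)-1,2,3-trimethylcyclohex-3-en-1-yl]ethyl}chroman-5-ol | COc1c(O)c2c(c(OC)c1OC)O[C@](C)(CC[C@]1(C)CCC=C(C)[C@H]1C)CC2 | intermediate
21 | ortho-quinone methide of 20 (C5=O, C4a=C4) | COC1=C(OC)C(OC)=C2O[C@](C)(CC[C@]3(C)CCC=C(C)[C@H]3C)CC=C2C1=O | intermediate
22 | (2R)-6,7,8-trimethoxy-2-methyl-2-{2-[(1S,2S)-1,2,3-trimethylcyclohex-3-en-1-yl]ethyl}-2H-chromen-5-ol | COc1c(O)c2c(c(OC)c1OC)O[C@](C)(CC[C@]1(C)CCC=C(C)[C@H]1C)C=C2 | target

**Step count**

Total steps: 10. Longest linear sequence: 10 steps, from hex-5-enal 1.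

**Steps most likely to fail, with fallbacks**

Step 2. Regiochemistry, endo/exo selectivity and enantiofacial control must all hold at once. The internal diene methyl opposes the terminal one, the formyl-endo preference may erode, and the acidic catalyst may oligomerise the diene or trigger an ene cyclisation of 2. The fallback sets C1′ by 1,2-induction in an enolate alkylation instead of in the cycloaddition; it sets out from 3 and rejoins the route at 4. Diene 3 and commercial (R)-3-acryloyl-4-benzyloxazolidin-2-one (Et2AlCl, CH2Cl2, −78 °C; chelate-controlled endo Diels–Alder with Re-face attack at Cα, which fixes C2′) should give (R)-4-benzyl-3-[(1S,2S)-2,3-dimethylcyclohex-3-ene-1-carbonyl]oxazolidin-2-one F1. MeOMgBr in MeOH/CH2Cl2 at 0 °C should give methyl (1S,2S)-2,3-dimethylcyclohex-3-ene-1-carboxylate F2. LDA in THF/DMPU at −78 °C, then 4-iodobut-1-ene, should alkylate the ester enolate anti to the neighbouring C2′ methyl and give methyl (1S,2R)-1-(but-3-en-1-yl)-2,3-dimethylcyclohex-3-ene-1-carboxylate F3. LiAlH4 should give [(1S,2R)-1-(but-3-en-1-yl)-2,3-dimethylcyclohex-3-en-1-yl]methanol F4, and Dess–Martin oxidation returns aldehyde 4.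

Step 5. Facial discrimination between the methyl group and the CH2CH2 chain of a dialkyl ketone may be too weak, giving C2 epimers that are unlikely to separate. The fallback sets the tertiary C–O centre by Sharpless epoxidation, which is chemoselective for the allylic alcohol over the ring alkene; it sets out from 7 and rejoins the route at 9. Triethyl phosphonoacetate/NaH in THF should give, after separation of the Z isomer, ethyl (2E)-3-methyl-5-[(1S,2S)-1,2,3-trimethylcyclohex-3-en-1-yl]pent-2-enoate F5. DIBAL at −78 °C should give (2E)-3-methyl-5-[(1S,2S)-1,2,3-trimethylcyclohex-3-en-1-yl]pent-2-en-1-ol F6. Ti(OiPr)4, D-(−)-diethyl tartrate and t-BuOOH (4 Å MS, CH2Cl2, −20 °C; the sense opposite to geraniol with the L-tartrate) should give [(2R,3R)-3-methyl-3-{2-[(1S,2S)-1,2,3-trimethylcyclohex-3-en-1-yl]ethyl}oxiran-2-yl]methanol F7. SO3·pyridine/DMSO/Et3N should give (2S,3R)-3-methyl-3-{2-[(1S,2S)-1,2,3-trimethylcyclohex-3-en-1-yl]ethyl}oxirane-2-carbaldehyde F8. Ph3P=CH2 in THF should give (2R,3R)-2-methyl-2-{2-[(1S,2S)-1,2,3-trimethylcyclohex-3-en-1-yl]ethyl}-3-vinyloxirane F9. Pd2(dba)3/PBu3 with HCO2H/Et3N in dioxane should then cleave the allylic C–O bond and deliver hydride to the internal allyl carbon, giving homoallylic alcohol 9 with the tertiary C–O bond intact.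

Step 10. Oxidation of the hydroquinone monoether at the ring (oxidative demethylation to the 5,8-quinone, or aryloxy–DDQ adducts) may outrun removal of the C4 hydrogen. The fallback masks the phenol so that dehydrogenation runs by benzylic hydride abstraction instead of phenol oxidation; it sets out from 20 and rejoins the route at 22. Ac2O/pyridine/DMAP should give (2R)-6,7,8-trimethoxy-2-methyl-2-{2-[(1S,2S)-1,2,3-trimethylcyclohex-3-en-1-yl]ethyl}chroman-5-yl acetate F10. DDQ in refluxing dioxane (C4 cation stabilised by O1 and the C7 methoxy group, then loss of the C3 proton) should give (2R)-6,7,8-trimethoxy-2-methyl-2-{2-[(1S,2S)-1,2,3-trimethylcyclohex-3-en-1-yl]ethyl}-2H-chromen-5-yl acetate F11. K2CO3 in MeOH under argon then frees the phenol to give 22.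

**Further compounds**

F1 | step 2 | (R)-4-benzyl-3-[(1S,2S)-2,3-dimethylcyclohex-3-ene-1-carbonyl]oxazolidin-2-one | O=C([C@H]1CCC=C(C)[C@H]1C)N1[C@H](Cc2ccccc2)COC1=O
F2 | step 2 | methyl (1S,2S)-2,3-dimethylcyclohex-3-ene-1-carboxylate | COC(=O)[C@H]1CCC=C(C)[C@H]1C
F3 | step 2 | methyl (1S,2R)-1-(but-3-en-1-yl)-2,3-dimethylcyclohex-3-ene-1-carboxylate | C=CCC[C@]1(C(=O)OC)CCC=C(C)[C@H]1C
F4 | step 2 | [(1S,2R)-1-(but-3-en-1-yl)-2,3-dimethylcyclohex-3-en-1-yl]methanol | C=CCC[C@]1(CO)CCC=C(C)[C@H]1C
F5 | step 5 | ethyl (2E)-3-methyl-5-[(1S,2S)-1,2,3-trimethylcyclohex-3-en-1-yl]pent-2-enoate | CCOC(=O)/C=C(\C)CC[C@]1(C)CCC=C(C)[C@H]1C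
F6 | step 5 | (2E)-3-methyl-5-[(1S,2S)-1,2,3-trimethylcyclohex-3-en-1-yl]pent-2-en-1-ol | OC/C=C(\C)CC[C@]1(C)CCC=C(C)[C@H]1C
F7 | step 5 | [(2R,3R)-3-methyl-3-{2-[(1S,2S)-1,2,3-trimethylcyclohex-3-en-1-yl]ethyl}oxiran-2-yl]methanol | OC[C@H]1O[C@]1(C)CC[C@]2(C)CCC=C(C)[C@H]2C
F8 | step 5 | (2S,3R)-3-methyl-3-{2-[(1S,2S)-1,2,3-trimethylcyclohex-3-en-1-yl]ethyl}oxirane-2-carbaldehyde | O=C[C@H]1O[C@]1(C)CC[C@]2(C)CCC=C(C)[C@H]2C
F9 | step 5 | (2R,3R)-2-methyl-2-{2-[(1S,2S)-1,2,3-trimethylcyclohex-3-en-1-yl]ethyl}-3-vinyloxirane | C=C[C@H]1O[C@]1(C)CC[C@]2(C)CCC=C(C)[C@H]2C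
F10 | step 10 | (2R)-6,7,8-trimethoxy-2-methyl-2-{2-[(1S,2S)-1,2,3-trimethylcyclohex-3-en-1-yl]ethyl}chroman-5-yl acetate | COc1c(OC(C)=O)c2c(c(OC)c1OC)O[C@](C)(CC[C@]1(C)CCC=C(C)[C@H]1C)CC2
F11 | step 10 | (2R)-6,7,8-trimethoxy-2-methyl-2-{2-[(1S,2S)-1,2,3-trimethylcyclohex-3-en-1-yl]ethyl}-2H-chromen-5-yl acetate | COc1c(OC(C)=O)c2c(c(OC)c1OC)O[C@](C)(CC[C@]1(C)CCC=C(C)[C@H]1C)C=C2
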